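## The problem

Abietane numbering is used throughout. The target is (5S,7S,10R,15S).

- Ring B is a boat bridged by the 20,7-lactone. C10–C20(=O)–O–C7 spans its 1,4-positions, so C10 and C7 are the bridgeheads of a 2-oxabicyclo[2.2.2]octan-3-one fused to the catechol ring (C8–C9) and to ring A (C5–C10).
- C10 is quaternary, benzylic, next to the C11 oxygen and carries the carboxyl carbon. C5 carries the CMe2 carbon C4. The C5–C10 bond therefore joins two crowded centres and must be trans (H5 anti to C20).
- C7 is not independent: the bridge can only close on the C20 face. C5 must be set relative to C10, and one core centre must be set absolutely.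
- C15 on the C13 side chain is insulated from the core by the flat arene. It needs its own reagent control.
- Ring C is penta-substituted (C8, C9, O11, O12, C13), and C13 must be distinguished from C14.
- The C7–O bond is a benzylic ester para to O12 (it ionises and hydrogenolyses). The free catechol oxidises easily. The primary acetate must survive the unmasking of the catechol.
- The feature used here is the second six-membered ring of the bicycle, O–C20–C10–C5–C6–C7. With C6=C7 in place of C7–O it is the product of a [3,3] shift of an ester enolate whose alcohol part is the allylic, benzylic C7 carbinol. The first ring, O–C20–C10–C9–C8–C7 (an isochroman-3-one), holds the two reacting ends together.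

## Retrosynthesis

**Side chain and protecting groups (22 ⇐ 21 ⇐ 20 ⇐ 18 ⇐ 17).** The O-methyl groups, the acetyl group and the C13–C15 bond are cut last. C15 needs catalyst control in any case. An aryl bromide is inert to every core-building step, whereas an isopropenyl group would not survive the acid of step 8. Bromide 17 has no side-chain stereocentre. The forward steps are a Suzuki coupling, an enantioselective hydroboration, acetylation, and a demethylation that spares acetate and lactone.

**Ring A (17 ⇐ 16 ⇐ 15).** C2–C3 is cut as a C2=C3 metathesis bond. Unlike a cut at C4–C5 or C1–C10, this touches no stereocentre and carries the quaternary C4 intact as a 2-methylbut-3-en-2-yl group. In 15 the allyl group on C10 and the vinyl group on C4 are held gauche by the bicycle, so ring closure and saturation (no new stereocentre) are all that is asked.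

**Key disconnection (15 ⇐ 14 ⇐ 13 ⇐ 12).** The lactone is opened at O–C7 to the styrene acid 14. The C10–C5 bond is then cut by a retro-[3,3] shift to ketene acetal 13 of the allylic lactone 12. Cutting C10–C5 and C6–C7 together as a cycloaddition would leave a planar precursor with no stereocentre; this cut keeps C7 as a stereocentre that carries the absolute configuration. Lactone 12 is a benzo-fused monocycle with one controlling centre. Product 15 is bridged and has three centres, one of them quaternary. The forward reaction must pass through the boat enforced by the arene bridge and must beat ionisation of the C7–O bond.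

**Lactone 12 (12 ⇐ 11 ⇐ 7 + 3).** C10–C1 is cut (enolate allylation). C7–C6 and O–C20 are cut (addition of an E-alkenylmetal from enyne 3 to aldehyde 7, then lactonisation). The only catalyst-controlled centre of the core is thus a secondary aryl alkenyl carbinol.

**Building blocks (7 ⇐ 6 ⇐ 5 ⇐ 4; 3 ⇐ 2 ⇐ 1).** Two electrophilic substitutions on the arylacetate place CHO at C8 and Br at C13; the in-plane C12 methoxy group and the twisted C11 methoxy group direct them. The reverse-prenyl unit comes from γ-attack of prenylmagnesium chloride 1 on a formyl donor and a one-carbon homologation of aldehyde 2.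

## Roads not taken

Alternative 1: The obvious route cuts C10–C1 and C4–C5. C10 is made by a catalytic asymmetric Michael addition of β-keto ester A1 to methyl vinyl ketone, followed by Robinson annulation to enone A2. After A2 the route still needs deconjugative gem-dimethylation at C4, removal of the C3 ketone, reduction of C5=C6 with H5 anti to the angular ester (not reliably trans next to an angular ester), and a separate benzylic oxidation and lactonisation at C7. The chosen plan fixes C5 and C10 in one sigmatropic step and gets C7–O from the same intermediate.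

Alternative 2: Cut C10–C5 and C6–C7 together. Formyl acid A3 is dehydrated (Ac2O, heat) to the 2-benzopyran-3-one A4, whose intramolecular Diels–Alder reaction gives A5 with rings A, B and the lactone in one step. The diene A4 is planar with enantiotopic faces, the tether has no stereocentre, C15 is too far away, and the unactivated vinyl group offers no hold for a chiral catalyst. A5 would therefore form racemic, with the exo/endo (trans/cis) choice also open. The chosen plan uses the same bicyclo[2.2.2] array but enters it from a stereocentre (C7).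

Alternative 3: Cut C4–C5 and C9–C10 in an enantioselective cationic polyene cyclisation of A6 to A7. The arene would close para to the C11 methoxy group (at C14) rather than at the crowded C9, giving the wrong ring-C pattern. C20 must be carried as CH2OR, because an ester on the central alkene stops the cation cascade, and then raised three oxidation levels. C7 needs a further oxidation. The chosen plan carries C20 as the lactone carbonyl from the first step.

Key step: step 8

Remark: the sense of induction of the chiral catalysts in steps 6 and 12 is assigned by analogy with simpler substrates and must be confirmed; both ligand antipodes are available.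

## Route

Step 1
Reactants: 1 3-methylbut-2-en-1-ylmagnesium chloride (prenylmagnesium chloride, commercial THF solution)
Product: 2 2,2-dimethylbut-3-enal
Conditions: DMF, THF, −20 °C → rt; 1 M HCl, 0 °C
Reagents that add atoms: N,N-dimethylformamide, CN(C)C=O
Why: Bouveault-type formylation; the allylic Grignard reagent reacts at its γ-carbon (SE2′), which puts the formyl group on the tertiary carbon and leaves the vinyl group; the aldehyde has no α-hydrogen.

Step 2
Reactants: 2 2,2-dimethylbut-3-enal
Product: 3 3,3-dimethylpent-1-en-4-yne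
Conditions: MeC(O)C(N2)P(O)(OMe)2, K2CO3, MeOH, 0 °C → rt
Reagents that add atoms: dimethyl (1-diazo-2-oxopropyl)phosphonate, CC(=O)C(=[N+]=[N-])P(=O)(OC)OC
Why: Ohira–Bestmann homologation of a non-enolisable aldehyde to the terminal alkyne under mild base; the volatile enyne is handled as a toluene solution.

Step 3
Reactants: 4 2-(2,3-dimethoxyphenyl)acetic acid
Product: 5 methyl 2-(2,3-dimethoxyphenyl)acetate
Conditions: MeOH, H2SO4 (cat.), reflux
Reagents that add atoms: methanol, CO
Why: Fischer esterification; the ester later serves as the acyl part of the lactone and tolerates the Lewis acid of step 4.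

Step 4
Reactants: 5 methyl 2-(2,3-dimethoxyphenyl)acetate
Product: 6 methyl 2-(6-formyl-2,3-dimethoxyphenyl)acetate
Conditions: Cl2CHOMe, TiCl4, CH2Cl2, −10 → 0 °C; H2O
Reagents that add atoms: dichloromethyl methyl ether, COC(Cl)Cl; water, O
Why: Rieche formylation; attack should go para to the C12 methoxy group, the only one that can lie in the ring plane (the C11 methoxy group is flanked on both sides), which is the position ortho to the CH2CO2Me group, as in the formylation of 2,3-dimethoxytoluene.

Step 5
Reactants: 6 methyl 2-(6-formyl-2,3-dimethoxyphenyl)acetate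
Product: 7 methyl 2-(4-bromo-6-formyl-2,3-dimethoxyphenyl)acetate
Conditions: Br2, NaOAc, AcOH, rt
Reagents that add atoms: bromine, BrBr
Why: Electrophilic aromatic bromination; C13 is ortho to the in-plane C12 methoxy group, para to the alkyl group and meta to CHO, whereas C14 is ortho to CHO and para only to the twisted C11 methoxy group (the same pattern directs bromination of 2,3,4-trimethoxybenzaldehyde to C5).

Step 6
Reactants: 3 3,3-dimethylpent-1-en-4-yne, 7 methyl 2-(4-bromo-6-formyl-2,3-dimethoxyphenyl)acetate
Product: 11 (1S)-7-bromo-1-[(1E)-3,3-dimethylpenta-1,4-dien-1-yl]-5,6-dimethoxy-1,4-dihydro-3H-2-benzopyran-3-one, via alkenylborane 8 (not isolated), via alkenylzinc 9 (not isolated), via hydroxy ester 10 (not isolated)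
Conditions: 3, Cy2BH, toluene, 0 °C → rt; Me2Zn, −78 °C; (−)-MIB (5 mol %), 7, −20 → 0 °C, then rt; aq NH4Cl
Reagents that add atoms: none
Why: Catalytic enantioselective alkenylzinc addition to an aryl aldehyde (syn-hydroboration of the terminal alkyne in preference to the neopentyl-type vinyl group fixes the E geometry, then B/Zn exchange); the amino alcohol ligand should direct Si-face attack to give the S carbinol, and the zinc alkoxide closes onto the neighbouring ester under non-acidic conditions, so the ionisable benzylic, allylic C7–O bond never meets acid.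

Step 7
Reactants: 11 (1S)-7-bromo-1-[(1E)-3,3-dimethylpenta-1,4-dien-1-yl]-5,6-dimethoxy-1,4-dihydro-3H-2-benzopyran-3-one
Product: 12 (1S,4RS)-7-bromo-1-[(1E)-3,3-dimethylpenta-1,4-dien-1-yl]-5,6-dimethoxy-4-(prop-2-en-1-yl)-1,4-dihydro-3H-2-benzopyran-3-one (both C4 epimers)
Conditions: LiHMDS, THF, −78 °C; allyl bromide, −78 → −40 °C
Reagents that add atoms: allyl bromide, C=CCBr
Why: Lithium enolate C-alkylation at the benzylic α-carbon of the lactone (C10), held at mono-allylation by stoichiometry; both C10 epimers are used because this centre becomes planar in step 8, and the cold basic medium leaves C7 untouched.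

Step 8
Reactants: 12 (1S,4RS)-7-bromo-1-[(1E)-3,3-dimethylpenta-1,4-dien-1-yl]-5,6-dimethoxy-4-(prop-2-en-1-yl)-1,4-dihydro-3H-2-benzopyran-3-one
Product: 15 (1R,2S,4S)-6-bromo-4-hydroxy-7,8-dimethoxy-2-(2-methylbut-3-en-2-yl)-1-(prop-2-en-1-yl)-1,2,3,4-tetrahydronaphthalene-1-carboxylic acid 1,4-lactone, via silyl ketene acetal 13 (not isolated), via dihydronaphthalene acid 14 (not isolated)
Conditions: KHMDS, TMSCl, THF–toluene, −78 → 80 °C; 1 M HCl; then TFA, CH2Cl2, 0 °C
Reagents that add atoms: none
Why: Deprotonation at C10 and O-silylation give ketene acetal 13, whose array C10=C20(OSi)–O–C7–C6=C5 undergoes the [3,3] shift that makes C10–C5, breaks O–C7 and moves the alkene to C6=C7 (Ireland–Claisen rearrangement); acid then protonates the electron-rich styrene at C6 and the C20 acid captures the C7 cation. The closest known reaction type is the ring-contracting Ireland–Claisen rearrangement of six-membered lactones that carry an alkenyl group on the carbinol carbon, which gives cyclohexene carboxylic acids through a boat transition state. Ring B is closed in the sigmatropic step (six-membered carbocycle by C–C bonding between the termini of the array), and the δ-lactone is closed afterwards by Markovnikov hydro-acyloxylation of C6=C7, a six-membered O-closure onto the benzylic cation that completes the 2-oxabicyclo[2.2.2]octanone. Because C7 and C10 are also joined through C8–C9 of the arene, the array can only be a boat with the alkenyl group axial on C7, so C5 reaches the face of C10 on which that group lies and C10 (R) follows from C7 (S) alone. In this boat the E alkene puts C4 anti to C9 and H5 anti to C20, which is the 5S configuration of the later trans A/B fusion; both C10 epimers of 12 converge in 13. C7 is re-formed with the only configuration the bridge allows (S), so the stereocentre that was spent is returned. The concerted shift must outrun heterolysis of the benzylic, allylic C7–O bond, which the neutral silyl ketene acetal in a non-polar medium and the pre-organised cyclic array should secure. Protonation must select C6=C7 over the allyl and vinyl groups and O-capture must beat attack of these alkenes on the cation, which the far higher basicity of the para-methoxy styrene and the placement of the acid across the ring should secure.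

Step 9
Reactants: 15 (1R,2S,4S)-6-bromo-4-hydroxy-7,8-dimethoxy-2-(2-methylbut-3-en-2-yl)-1-(prop-2-en-1-yl)-1,2,3,4-tetrahydronaphthalene-1-carboxylic acid 1,4-lactone
Product: 16 (4aR,9S,10aS)-7-bromo-5,6-dimethoxy-1,1-dimethyl-1,9,10,10a-tetrahydro-4H-9,4a-(epoxymethano)phenanthren-12-one (ring-A alkene at abietane C2=C3)
Conditions: Hoveyda–Grubbs II (5 mol %), toluene, 80 °C
Reagents that add atoms: none
Why: Ring-closing metathesis of the allyl group with the hindered vinyl group on the quaternary carbon, with loss of ethene; the bicycle holds the two groups gauche, as C1 and C4 are in the final chair, and no stereocentre is touched.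

Step 10
Reactants: 16 (4aR,9S,10aS)-7-bromo-5,6-dimethoxy-1,1-dimethyl-1,9,10,10a-tetrahydro-4H-9,4a-(epoxymethano)phenanthren-12-one
Product: 17 (4aR,9S,10aS)-7-bromo-5,6-dimethoxy-1,1-dimethyl-1,3,4,9,10,10a-hexahydro-2H-9,4a-(epoxymethano)phenanthren-12-one
Conditions: H2 (1 atm), [Ir(cod)(PCy3)(py)]PF6 (5 mol %), CH2Cl2, rt
Reagents that add atoms: none
Why: Homogeneous hydrogenation of the hindered cis-disubstituted ring alkene with Crabtree's catalyst; no stereocentre is formed, and the aryl bromide and the benzylic lactone C–O bond, both at risk over heterogeneous palladium, are kept.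

Step 11
Reactants: 17 (4aR,9S,10aS)-7-bromo-5,6-dimethoxy-1,1-dimethyl-1,3,4,9,10,10a-hexahydro-2H-9,4a-(epoxymethano)phenanthren-12-one
Product: 18 (4aR,9S,10aS)-5,6-dimethoxy-1,1-dimethyl-7-(prop-1-en-2-yl)-1,3,4,9,10,10a-hexahydro-2H-9,4a-(epoxymethano)phenanthren-12-one
Conditions: isopropenyl-Bpin, Pd(dppf)Cl2 (5 mol %), K3PO4, dioxane–H2O, 80 °C
Reagents that add atoms: 4,4,5,5-tetramethyl-2-(prop-1-en-2-yl)-1,3,2-dioxaborolane, CC(=C)B1OC(C)(C)C(C)(C)O1
Why: Suzuki–Miyaura coupling of an aryl bromide with one ortho substituent; if base opens the lactone, it can only re-close with the same configuration on acidic work-up.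

Step 12
Reactants: 18 (4aR,9S,10aS)-5,6-dimethoxy-1,1-dimethyl-7-(prop-1-en-2-yl)-1,3,4,9,10,10a-hexahydro-2H-9,4a-(epoxymethano)phenanthren-12-one
Product: 20 (4aR,9S,10aS)-7-[(2S)-1-hydroxypropan-2-yl]-5,6-dimethoxy-1,1-dimethyl-1,3,4,9,10,10a-hexahydro-2H-9,4a-(epoxymethano)phenanthren-12-one, via alkyl pinacolboronate 19 (not isolated)
Conditions: HBpin, CoCl2·chiral iminopyridine–oxazoline ligand (3 mol %), NaBHEt3 (cat.), THF, rt; then NaBO3·4H2O, THF–H2O
Reagents that add atoms: sodium perborate, [Na+].[O-]OB=O (hydroxyl oxygen); pinacolborane, CC1(C)OBOC1(C)C (boron of 19)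
Why: Catalyst-controlled anti-Markovnikov hydroboration of a 1,1-disubstituted aryl alkene (cobalt hydride with a chiral ligand, a reaction type established for α-methylstyrenes), then oxidation with retention; C15 is set by the ligand (antipode chosen for 15S) because the core centres are too remote to help or interfere.

Step 13
Reactants: 20 (4aR,9S,10aS)-7-[(2S)-1-hydroxypropan-2-yl]-5,6-dimethoxy-1,1-dimethyl-1,3,4,9,10,10a-hexahydro-2H-9,4a-(epoxymethano)phenanthren-12-one
Product: 21 (2S)-2-[(4aR,9S,10aS)-5,6-dimethoxy-1,1-dimethyl-12-oxo-1,3,4,9,10,10a-hexahydro-2H-9,4a-(epoxymethano)phenanthren-7-yl]propyl acetate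
Conditions: Ac2O, pyridine, DMAP (cat.), CH2Cl2, 0 °C → rt
Reagents that add atoms: acetic anhydride, CC(=O)OC(C)=O
Why: Acylation of the only free hydroxyl group; C15 is not epimerisable under these conditions.

Step 14
Reactants: 21 (2S)-2-[(4aR,9S,10aS)-5,6-dimethoxy-1,1-dimethyl-12-oxo-1,3,4,9,10,10a-hexahydro-2H-9,4a-(epoxymethano)phenanthren-7-yl]propyl acetate
Product: 22 (2S)-2-[(4aR,9S,10aS)-5,6-dihydroxy-1,1-dimethyl-12-oxo-1,3,4,9,10,10a-hexahydro-2H-9,4a-(epoxymethano)phenanthren-7-yl]propyl acetate (target)
Conditions: BBr3, CH2Cl2, −78 → −20 °C; aq NaHCO3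
Reagents that add atoms: none
Why: Lewis acid O-demethylation of the catechol dimethyl ether through the cyclic borate at low temperature, where alkyl acetates and lactones are normally retained; if the C7–O bond ionises transiently, the lactone can only re-close with the same configuration.

## Compound list

1 | 3-methylbut-2-en-1-ylmagnesium chloride | CC(C)=CC[Mg]Cl | starting material
2 | 2,2-dimethylbut-3-enal | CC(C)(C=C)C=O | intermediate
3 | 3,3-dimethylpent-1-en-4-yne | C#CC(C)(C)C=C | intermediate
4 | 2-(2,3-dimethoxyphenyl)acetic acid | COc1cccc(CC(=O)O)c1OC | starting material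
5 | methyl 2-(2,3-dimethoxyphenyl)acetate | COC(=O)Cc1cccc(OC)c1OC | intermediate
6 | methyl 2-(6-formyl-2,3-dimethoxyphenyl)acetate | COC(=O)Cc1c(C=O)ccc(OC)c1OC | intermediate
7 | methyl 2-(4-bromo-6-formyl-2,3-dimethoxyphenyl)acetate | COC(=O)Cc1c(C=O)cc(Br)c(OC)c1OC | intermediate
8 | dicyclohexyl[(1E)-3,3-dimethylpenta-1,4-dien-1-yl]borane | C=CC(C)(C)/C=C/B(C1CCCCC1)C1CCCCC1 | intermediate
9 | [(1E)-3,3-dimethylpenta-1,4-dien-1-yl](methyl)zinc | C=CC(C)(C)/C=C/[Zn]C | intermediate
10 | methyl 2-{4-bromo-6-[(1S,2E)-1-hydroxy-4,4-dimethylhexa-2,5-dien-1-yl]-2,3-dimethoxyphenyl}acetate (formed as its zinc alkoxide) | COC(=O)Cc1c(OC)c(OC)c(Br)cc1[C@@H](O)/C=C/C(C)(C)C=C | intermediate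
11 | (1S)-7-bromo-1-[(1E)-3,3-dimethylpenta-1,4-dien-1-yl]-5,6-dimethoxy-1,4-dihydro-3H-2-benzopyran-3-one | O=C1Cc2c(OC)c(OC)c(Br)cc2[C@H](/C=C/C(C)(C)C=C)O1 | intermediate
12 | (1S,4RS)-7-bromo-1-[(1E)-3,3-dimethylpenta-1,4-dien-1-yl]-5,6-dimethoxy-4-(prop-2-en-1-yl)-1,4-dihydro-3H-2-benzopyran-3-one | O=C1C(CC=C)c2c(OC)c(OC)c(Br)cc2[C@H](/C=C/C(C)(C)C=C)O1 | intermediate
13 | {[(1S)-7-bromo-1-[(1E)-3,3-dimethylpenta-1,4-dien-1-yl]-5,6-dimethoxy-4-(prop-2-en-1-yl)-1H-2-benzopyran-3-yl]oxy}trimethylsilane | C[Si](C)(C)OC1=C(CC=C)c2c(OC)c(OC)c(Br)cc2[C@H](/C=C/C(C)(C)C=C)O1 | intermediate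
14 | (1R,2S)-6-bromo-7,8-dimethoxy-2-(2-methylbut-3-en-2-yl)-1-(prop-2-en-1-yl)-1,2-dihydronaphthalene-1-carboxylic acid | OC(=O)[C@]1(CC=C)[C@H](C(C)(C)C=C)C=Cc2cc(Br)c(OC)c(OC)c21 | intermediate
15 | (1R,2S,4S)-6-bromo-4-hydroxy-7,8-dimethoxy-2-(2-methylbut-3-en-2-yl)-1-(prop-2-en-1-yl)-1,2,3,4-tetrahydronaphthalene-1-carboxylic acid 1,4-lactone (abietane C5 S, C7 S, C10 R) | Brc1cc2c(c(OC)c1OC)[C@@]1(CC=C)[C@H](C(C)(C)C=C)C[C@@H]2OC1=O | intermediate
16 | (4aR,9S,10aS)-7-bromo-5,6-dimethoxy-1,1-dimethyl-1,9,10,10a-tetrahydro-4H-9,4a-(epoxymethano)phenanthren-12-one | Brc1cc2c(c(OC)c1OC)[C@@]13CC=CC(C)(C)[C@@H]1C[C@@H]2OC3=O | intermediate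
17 | (4aR,9S,10aS)-7-bromo-5,6-dimethoxy-1,1-dimethyl-1,3,4,9,10,10a-hexahydro-2H-9,4a-(epoxymethano)phenanthren-12-one | Brc1cc2c(c(OC)c1OC)[C@@]13CCCC(C)(C)[C@@H]1C[C@@H]2OC3=O | intermediate
18 | (4aR,9S,10aS)-5,6-dimethoxy-1,1-dimethyl-7-(prop-1-en-2-yl)-1,3,4,9,10,10a-hexahydro-2H-9,4a-(epoxymethano)phenanthren-12-one | C=C(C)c1cc2c(c(OC)c1OC)[C@@]13CCCC(C)(C)[C@@H]1C[C@@H]2OC3=O | intermediate
19 | 2-{(2R)-2-[(4aR,9S,10aS)-5,6-dimethoxy-1,1-dimethyl-12-oxo-1,3,4,9,10,10a-hexahydro-2H-9,4a-(epoxymethano)phenanthren-7-yl]propyl}-4,4,5,5-tetramethyl-1,3,2-dioxaborolane | CC1(C)OB(C[C@@H](C)c2cc3c(c(OC)c2OC)[C@@]24CCCC(C)(C)[C@@H]2C[C@@H]3OC4=O)OC1(C)C | intermediate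
20 | (4aR,9S,10aS)-7-[(2S)-1-hydroxypropan-2-yl]-5,6-dimethoxy-1,1-dimethyl-1,3,4,9,10,10a-hexahydro-2H-9,4a-(epoxymethano)phenanthren-12-one | OC[C@@H](C)c1cc2c(c(OC)c1OC)[C@@]13CCCC(C)(C)[C@@H]1C[C@@H]2OC3=O | intermediate
21 | (2S)-2-[(4aR,9S,10aS)-5,6-dimethoxy-1,1-dimethyl-12-oxo-1,3,4,9,10,10a-hexahydro-2H-9,4a-(epoxymethano)phenanthren-7-yl]propyl acetate | CC(=O)OC[C@@H](C)c1cc2c(c(OC)c1OC)[C@@]13CCCC(C)(C)[C@@H]1C[C@@H]2OC3=O | intermediate
22 | (2S)-2-[(4aR,9S,10aS)-5,6-dihydroxy-1,1-dimethyl-12-oxo-1,3,4,9,10,10a-hexahydro-2H-9,4a-(epoxymethano)phenanthren-7-yl]propyl acetate | CC(=O)OC[C@@H](C)c1cc2c(c(O)c1O)[C@@]13CCCC(C)(C)[C@@H]1C[C@@H]2OC3=O | target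

## Step count and least certain steps

Total: 14 steps. Longest linear sequence: 12 steps (4 → 22, steps 3 to 14).

**Step 8 (key step).** The boat places the CMe2 group on C5 directly over the allyl CH2 on C10. This compression may slow the sigmatropic shift enough for heterolysis of the benzylic, allylic C7–O bond (loss of stereochemical information, allylic scrambling) or silyl migration to compete. In the acid stage, the pendant alkenes may attack the C7 cation. Fallback: change the order so that the rearrangement forms a tertiary, not a quaternary, C10. Set out from 11. Enolisation and silylation (KHMDS, TMSCl) give {[(1S)-7-bromo-1-[(1E)-3,3-dimethylpenta-1,4-dien-1-yl]-5,6-dimethoxy-1H-2-benzopyran-3-yl]oxy}trimethylsilane F1, in which only a hydrogen lies under C4. Its rearrangement and hydrolysis give (1R,2R)-6-bromo-7,8-dimethoxy-2-(2-methylbut-3-en-2-yl)-1,2-dihydronaphthalene-1-carboxylic acid F2. The dianion of this acid (2 equiv LDA) is allylated anti to the pseudo-axial tert-alkyl group on C5. This gives 14, where the route is rejoined at the acid treatment of step 8.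

**Step 6.** Face selection at the aldehyde may be incomplete, because the ortho CH2CO2Me group can chelate zinc. Methyl transfer may compete. The product may lose configuration by ionisation on acidic supports. Fallback: set C7 by reduction instead of addition. From 7 and 3, the same alkenylzinc addition without ligand, quenched cold, gives racemic methyl 2-{4-bromo-6-[(2E)-1-hydroxy-4,4-dimethylhexa-2,5-dien-1-yl]-2,3-dimethoxyphenyl}acetate F3. MnO2 oxidises it to methyl 2-{4-bromo-6-[(2E)-4,4-dimethylhexa-2,5-dienoyl]-2,3-dimethoxyphenyl}acetate F4. Enantioselective carbonyl reduction (oxazaborolidine-catalysed borane reduction, or a ketoreductase if aryl and alkenyl are not told apart) gives 10. Base (DBU) lactonises 10 to 11, where the route is rejoined.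

**Step 12.** The ortho methoxy group may erode facial selection at the alkene, and hydride may attack the lactone. Fallback: separate the epimers by an enzyme that also installs the acetate. From 18, 9-BBN gives the B-alkyl-9-borabicyclo[3.3.1]nonane adduct F5 as both C15 epimers, and NaBO3 oxidises it to 20 together with its epimer (4aR,9S,10aS)-7-[(2R)-1-hydroxypropan-2-yl]-5,6-dimethoxy-1,1-dimethyl-1,3,4,9,10,10a-hexahydro-2H-9,4a-(epoxymethano)phenanthren-12-one F6. A lipase with vinyl acetate distinguishes 2-arylpropan-1-ols at the centre next to CH2OH; taken here to acylate the 15S epimer, it gives 21 directly and leaves F6. The route is rejoined at 21 and step 13 is skipped.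

**Step 14.** The acetate may be cleaved or turned into a bromide. The lactone may open with elimination toward the 6,7-alkene. The catechol may oxidise during work-up. Fallback: unmask before acylation and differentiate the esters afterwards. From 20, BBr3 at low temperature gives (4aR,9S,10aS)-5,6-dihydroxy-7-[(2S)-1-hydroxypropan-2-yl]-1,1-dimethyl-1,3,4,9,10,10a-hexahydro-2H-9,4a-(epoxymethano)phenanthren-12-one F7. Ac2O and pyridine give the triacetate (4aR,9S,10aS)-7-[(2S)-1-acetoxypropan-2-yl]-1,1-dimethyl-12-oxo-1,3,4,9,10,10a-hexahydro-2H-9,4a-(epoxymethano)phenanthrene-5,6-diyl diacetate F8. Mild aminolysis (NH4OAc, aqueous MeOH) removes only the two aryl acetates, which are far more labile than the alkyl acetate; the hindered C11 acetate can leave after migration to O12. This gives 22.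

## Further compounds

F1 | step 8 | {[(1S)-7-bromo-1-[(1E)-3,3-dimethylpenta-1,4-dien-1-yl]-5,6-dimethoxy-1H-2-benzopyran-3-yl]oxy}trimethylsilane | C[Si](C)(C)OC1=Cc2c(OC)c(OC)c(Br)cc2[C@H](/C=C/C(C)(C)C=C)O1
F2 | step 8 | (1R,2R)-6-bromo-7,8-dimethoxy-2-(2-methylbut-3-en-2-yl)-1,2-dihydronaphthalene-1-carboxylic acid | OC(=O)[C@@H]1[C@H](C(C)(C)C=C)C=Cc2cc(Br)c(OC)c(OC)c21
F3 | step 6 | methyl 2-{4-bromo-6-[(2E)-1-hydroxy-4,4-dimethylhexa-2,5-dien-1-yl]-2,3-dimethoxyphenyl}acetate (racemic) | COC(=O)Cc1c(OC)c(OC)c(Br)cc1C(O)/C=C/C(C)(C)C=C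
F4 | step 6 | methyl 2-{4-bromo-6-[(2E)-4,4-dimethylhexa-2,5-dienoyl]-2,3-dimethoxyphenyl}acetate | COC(=O)Cc1c(OC)c(OC)c(Br)cc1C(=O)/C=C/C(C)(C)C=C
F5 | step 12 | (4aR,9S,10aS)-7-[1-(9-borabicyclo[3.3.1]nonan-9-yl)propan-2-yl]-5,6-dimethoxy-1,1-dimethyl-1,3,4,9,10,10a-hexahydro-2H-9,4a-(epoxymethano)phenanthren-12-one (both C15 epimers) | CC(CB1C2CCCC1CCC2)c1cc2c(c(OC)c1OC)[C@@]13CCCC(C)(C)[C@@H]1C[C@@H]2OC3=O
F6 | step 12 | (4aR,9S,10aS)-7-[(2R)-1-hydroxypropan-2-yl]-5,6-dimethoxy-1,1-dimethyl-1,3,4,9,10,10a-hexahydro-2H-9,4a-(epoxymethano)phenanthren-12-one | OC[C@H](C)c1cc2c(c(OC)c1OC)[C@@]13CCCC(C)(C)[C@@H]1C[C@@H]2OC3=O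
F7 | step 14 | (4aR,9S,10aS)-5,6-dihydroxy-7-[(2S)-1-hydroxypropan-2-yl]-1,1-dimethyl-1,3,4,9,10,10a-hexahydro-2H-9,4a-(epoxymethano)phenanthren-12-one | OC[C@@H](C)c1cc2c(c(O)c1O)[C@@]13CCCC(C)(C)[C@@H]1C[C@@H]2OC3=O
F8 | step 14 | (4aR,9S,10aS)-7-[(2S)-1-acetoxypropan-2-yl]-1,1-dimethyl-12-oxo-1,3,4,9,10,10a-hexahydro-2H-9,4a-(epoxymethano)phenanthrene-5,6-diyl diacetate | CC(=O)OC[C@@H](C)c1cc2c(c(OC(C)=O)c1OC(C)=O)[C@@]13CCCC(C)(C)[C@@H]1C[C@@H]2OC3=O
A1 | alternative 1 | methyl 6-bromo-7,8-dimethoxy-2-oxo-1,2,3,4-tetrahydronaphthalene-1-carboxylate | COC(=O)C1C(=O)CCc2cc(Br)c(OC)c(OC)c21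
A2 | alternative 1 | methyl 6-bromo-7,8-dimethoxy-3-oxo-1,2,3,9,10-pentahydrophenanthrene-4a-carboxylate type Robinson enone (natural C10 configuration; abietane C3 ketone, C4=C5) | COC(=O)[C@]12CCC(=O)C=C1CCc1cc(Br)c(OC)c(OC)c12
A3 | alternative 2 | 2-(4-bromo-6-formyl-2,3-dimethoxyphenyl)-6,6-dimethyloct-7-enoic acid (racemic) | OC(=O)C(CCCC(C)(C)C=C)c1c(C=O)cc(Br)c(OC)c1OC
A4 | alternative 2 | 7-bromo-4-(4,4-dimethylhex-5-en-1-yl)-5,6-dimethoxy-3H-2-benzopyran-3-one | O=C1OC=C2C=C(Br)C(OC)=C(OC)C2=C1CCCC(C)(C)C=C
A5 | alternative 2 | 7-bromo-5,6-dimethoxy-1,1-dimethyl-1,3,4,9,10,10a-hexahydro-2H-9,4a-(epoxymethano)phenanthren-12-one (racemic, ring fusion not controlled) | Brc1cc2c(c(OC)c1OC)C13CCCC(C)(C)C1CC2OC3=O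
A6 | alternative 3 | 5-{(3Z)-3-[(benzyloxy)methyl]-7-methylocta-3,6-dien-1-yl}-1-bromo-2,3-dimethoxybenzene | CC(C)=CCC/C(COCc1ccccc1)=C/CCc1cc(OC)c(OC)c(Br)c1
A7 | alternative 3 | (4aR,10aS)-4a-[(benzyloxy)methyl]-7-bromo-5,6-dimethoxy-1,1-dimethyl-1,2,3,4,4a,9,10,10a-octahydrophenanthrene (natural C5 and C10 arrangement) | COc1c(Br)cc2c(c1OC)[C@@]1(COCc3ccccc3)CCCC(C)(C)[C@@H]1CC2
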